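**Retrosynthetic overview**

1. The last bond made is C6–O of the γ-lactone (ring O, C6, C7, C11, C12), by Pd(0) opening of a C4 spiro vinyl oxirane with the C12 acid. The plan rests on the unit O–C6–C5=C4–C15–OH (a 4-acyloxybut-2-en-1-ol), in which the acid carbon C12 is tied to C6 through C11 and C7.
2. The ten-membered carbocycle (C1–C10) is closed before that by Z-selective ring-closing metathesis at the disubstituted C5=C6 bond of a bis-vinyl precursor that already carries both oxiranes and the C8 angelate.
3. C4 comes from Sharpless epoxidation of a 2-substituted allylic alcohol (then oxidation and Wittig), C1/C10 from OH-directed peracid epoxidation, and C2 from Keck allylation of an E-enal.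
4. C7 comes from anti-selective vinyl cuprate addition to a γ-silyloxy enoate (Mannich trapping gives the α-methylene ester), C8 from methyl (S)-glycidate, and C9–C10 from copper-catalysed opening of the glycidate by an E-alkenyl Grignard reagent.
5. Ring order: carbocycle first (metathesis), lactone last (palladium); the two oxiranes are spectators in the metathesis and the C1–C10 oxirane also in the lactonisation.

Key step: step 21

Remark: locants C1–C15 are germacrane numbers. A 2-(alkoxycarbonyl)allyl-metal addition to a C8 aldehyde is expected to give the 7,8-syn series, so the 7,8-anti pair (7R,8S) is built by conjugate addition instead. The C12 acid is carried as its 2-(trimethylsilyl)ethyl (TMSE) ester.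

**Route**

Step 1
Reactants: 1 1,1-diethoxybut-2-yne
Product: 3 (E)-1,1-diethoxy-3-iodobut-2-ene, via alkenylzirconocene chloride 2 (not isolated)
Conditions: Cp2Zr(H)Cl, THF, rt; then I2, 0 °C
Reagents that add atoms: iodine, II; zirconocene chloride hydride, [H][Zr](Cl)(C1C=CC=C1)C1C=CC=C1 (kept only in 2)
Why: Hydrozirconation–iodination: syn addition of Zr–H should put the metal on the methyl-bearing, less hindered alkyne carbon, and iodinolysis with retention should give the iodide with I trans to the acetal carbon, which fixes the later E-C1=C10 geometry.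

Step 2
Reactants: 3 (E)-1,1-diethoxy-3-iodobut-2-ene; 4 methyl (S)-oxirane-2-carboxylate
Product: 7 methyl (2S,4E)-6,6-diethoxy-2-hydroxy-4-methylhex-4-enoate, via alkenyllithium 5 (not isolated), via alkenylmagnesium bromide 6 (not isolated)
Conditions: t-BuLi (2 equiv), Et2O, −78 °C; MgBr2·OEt2; then 4, CuI (10 mol%), THF, −40 °C; H2O
Reagents that add atoms: tert-butyllithium, [Li]C(C)(C)C (Li only in 5); magnesium bromide, Br[Mg]Br (only in 6)
Why: Iodine–lithium exchange and transmetalation keep the alkene geometry, and the copper-catalysed Grignard opening of the glycidate at its CH2 terminus (SN2) should form C9–C10 while C8 (S) is taken over unchanged from 4.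

Step 3
Reactants: 7 methyl (2S,4E)-6,6-diethoxy-2-hydroxy-4-methylhex-4-enoate
Product: 8 methyl (2S,4E)-6,6-diethoxy-4-methyl-2-(triethylsilyloxy)hex-4-enoate
Conditions: TESCl, imidazole, CH2Cl2, 0 °C
Reagents that add atoms: chlorotriethylsilane, CC[Si](Cl)(CC)CC
Why: Standard silylation of a secondary alcohol; the TES ether is the non-chelating C8 substituent wanted for the later Felkin-type addition.

Step 4
Reactants: 9 (diethoxyphosphoryl)acetic acid
Product: 10 2-(trimethylsilyl)ethyl (diethoxyphosphoryl)acetate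
Conditions: Me3SiCH2CH2OH, DCC, DMAP (cat.), CH2Cl2, 0 °C to rt
Reagents that add atoms: 2-(trimethylsilyl)ethanol, C[Si](C)(C)CCO
Why: Steglich esterification gives the Horner–Wadsworth–Emmons reagent that brings in C11 and C12 as a fluoride-labile ester.

Step 5
Reactants: 8 methyl (2S,4E)-6,6-diethoxy-4-methyl-2-(triethylsilyloxy)hex-4-enoate; 10 2-(trimethylsilyl)ethyl (diethoxyphosphoryl)acetate
Product: 12 2-(trimethylsilyl)ethyl (2E,4S,6E)-8,8-diethoxy-6-methyl-4-(triethylsilyloxy)octa-2,6-dienoate, via silyloxy aldehyde 11 (not isolated)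
Conditions: DIBAL-H (1.1 equiv), CH2Cl2, −78 °C; then 10/NaH in THF, −78 °C to rt
Reagents that add atoms: none
Why: DIBAL half-reduction of the α-silyloxy ester to the aluminium hemiacetal and Horner–Wadsworth–Emmons olefination in the same flask should give the E-enoate without long exposure of the epimerisable aldehyde to base.

Step 6
Reactants: 12 2-(trimethylsilyl)ethyl (2E,4S,6E)-8,8-diethoxy-6-methyl-4-(triethylsilyloxy)octa-2,6-dienoate
Product: 14 2-(trimethylsilyl)ethyl (3R,4S,6E)-2-[(dimethylamino)methyl]-8,8-diethoxy-3-ethenyl-6-methyl-4-(triethylsilyloxy)oct-6-enoate (both C2 epimers), via silyl ketene acetal 13 (not isolated)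
Conditions: CH2=CHMgBr, CuBr·SMe2 (20 mol%), TMSCl, THF, −78 °C; then CH2=NMe2+ I−, CH2Cl2, −78 °C to rt; aq. NaHCO3
Reagents that add atoms: vinylmagnesium bromide, C=C[Mg]Br; N,N-dimethylmethyleneiminium iodide, C=[N+](C)C.[I-]; chlorotrimethylsilane, C[Si](C)(C)Cl (kept only in 13)
Why: TMSCl-accelerated copper-catalysed conjugate addition: Felkin–Anh attack anti to the C8–OSi bond should set C7 as R (7,8-anti), and the silyl ketene acetal is then aminomethylated at C11 by the iminium salt (Mannich reaction), the C11 centre being lost in step 7.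

Step 7
Reactants: 14 2-(trimethylsilyl)ethyl (3R,4S,6E)-2-[(dimethylamino)methyl]-8,8-diethoxy-3-ethenyl-6-methyl-4-(triethylsilyloxy)oct-6-enoate
Product: 16 2-(trimethylsilyl)ethyl (3R,4S,6E)-8,8-diethoxy-3-ethenyl-6-methyl-2-methylidene-4-(triethylsilyloxy)oct-6-enoate, via trimethylammonium iodide 15 (not isolated)
Conditions: MeI, CH2Cl2, rt; then DBU, rt
Reagents that add atoms: iodomethane, CI (kept only in 15)
Why: Quaternisation and base-induced loss of trimethylamine (Hofmann-type E1cB elimination of a Mannich base) can only form the C11=C13 methylene bond.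

Step 8
Reactants: 16 2-(trimethylsilyl)ethyl (3R,4S,6E)-8,8-diethoxy-3-ethenyl-6-methyl-2-methylidene-4-(triethylsilyloxy)oct-6-enoate
Product: 17 2-(trimethylsilyl)ethyl (3R,4S,6E)-3-ethenyl-4-hydroxy-6-methyl-2-methylidene-8-oxooct-6-enoate
Conditions: AcOH/THF/H2O (3:1:1), rt
Reagents that add atoms: water, O
Why: Mild aqueous acid cleaves the secondary TES ether and hydrolyses the allylic acetal to the conjugated E-enal in one operation, and should leave the TMSE ester untouched.

Step 9
Reactants: 17 2-(trimethylsilyl)ethyl (3R,4S,6E)-3-ethenyl-4-hydroxy-6-methyl-2-methylidene-8-oxooct-6-enoate; 18 angelic acid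
Product: 19 2-(trimethylsilyl)ethyl (3R,4S,6E)-3-ethenyl-6-methyl-2-methylidene-4-{[(2Z)-2-methylbut-2-enoyl]oxy}-8-oxooct-6-enoate
Conditions: 18, 2,4,6-Cl3C6H2COCl, Et3N, toluene, rt; then 17, 75 °C
Reagents that add atoms: none
Why: Yamaguchi esterification through the mixed anhydride, run without DMAP, should acylate the hindered C8 alcohol before it can lactonise onto C12 and should avoid Z-to-E isomerisation of the angelate.

Step 10
Reactants: 20 3-chloro-2-(chloromethyl)prop-1-ene
Product: 21 1-({[2-(chloromethyl)prop-2-en-1-yl]oxy}methyl)-4-methoxybenzene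
Conditions: 4-MeOC6H4CH2OH, NaH, THF, 0 °C to rt (20 in excess)
Reagents that add atoms: 4-methoxybenzyl alcohol, COc1ccc(CO)cc1
Why: Williamson ether synthesis; an excess of the symmetrical dichloride limits double substitution.

Step 11
Reactants: 21 1-({[2-(chloromethyl)prop-2-en-1-yl]oxy}methyl)-4-methoxybenzene
Product: 22 tributyl(2-{[(4-methoxybenzyl)oxy]methyl}prop-2-en-1-yl)stannane
Conditions: Bu3SnH, LDA, THF, −78 °C; then 21
Reagents that add atoms: tributyltin hydride, CCCC[SnH](CCCC)CCCC
Why: SN2 displacement of the allylic chloride by tributylstannyllithium gives the 2-substituted allylstannane that carries C3, C4, C5 and C15.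

Step 12
Reactants: 19 angelate enal; 22 tributyl(2-{[(4-methoxybenzyl)oxy]methyl}prop-2-en-1-yl)stannane
Product: 23 2-(trimethylsilyl)ethyl (3R,4S,6E,8S)-3-ethenyl-8-hydroxy-10-{[(4-methoxybenzyl)oxy]methyl}-6-methyl-2-methylidene-4-{[(2Z)-2-methylbut-2-enoyl]oxy}undeca-6,10-dienoate
Conditions: (S)-BINOL (20 mol%), Ti(OiPr)4 (10 mol%), 4 Å MS, CH2Cl2, −20 °C; aq. NaHCO3
Reagents that add atoms: none
Why: Keck asymmetric allylation: the (S)-BINOL–titanium catalyst directs the allylstannane to the Si face of the enal, which should give the 2S alcohol under catalyst control, independently of the remote C7/C8 centres.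

Step 13
Reactants: 23 Keck alcohol (2S)
Product: 24 (1R,2S,10R)-1,10-epoxy alcohol
Conditions: mCPBA, NaHCO3, CH2Cl2, −20 to 0 °C
Reagents that add atoms: 3-chloroperoxybenzoic acid, OOC(=O)c1cccc(Cl)c1
Why: Hydroxyl-directed Prilezhaev epoxidation of the most electron-rich alkene: A1,3 strain with the cis C14 methyl holds C2–H in the alkene plane, so oxygen delivery syn to the OH should give the threo epoxy alcohol, which is 1R,10R.

Step 14
Reactants: 24 (1R,2S,10R)-1,10-epoxy alcohol
Product: 25 C2 triethylsilyl ether of 24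
Conditions: TESCl, imidazole, DMF, 0 °C
Reagents that add atoms: chlorotriethylsilane, CC[Si](Cl)(CC)CC
Why: Silylation protects C2–OH against the later oxidation; the TES ether falls in the fluoride step together with the TMSE ester.

Step 15
Reactants: 25 C2 triethylsilyl ether
Product: 26 C5 allylic alcohol (PMB removed)
Conditions: DDQ, CH2Cl2/pH 7 buffer, 0 °C
Reagents that add atoms: none
Why: Oxidative cleavage of the PMB ether by DDQ under buffered conditions should free the 2-substituted allylic alcohol without touching oxirane, silyl ether or esters.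

Step 16
Reactants: 26 C5 allylic alcohol
Product: 27 (4S)-4,15-epoxy C5 alcohol
Conditions: Ti(OiPr)4 (10 mol%), L-(+)-DET (12 mol%), t-BuOOH, 4 Å MS, CH2Cl2, −20 °C
Reagents that add atoms: tert-butyl hydroperoxide, CC(C)(C)OO
Why: Sharpless asymmetric epoxidation under reagent control: with L-(+)-diethyl tartrate the oxygen goes to the face of the 1,1-disubstituted alkene that gives the 4S oxirane, the sense in which 2-methylallyl alcohol gives (S)-2-methylglycidol.

Step 17
Reactants: 27 (4S)-4,15-epoxy C5 alcohol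
Product: 28 C5 epoxy aldehyde
Conditions: Dess–Martin periodinane, NaHCO3, CH2Cl2, 0 °C
Reagents that add atoms: none
Why: Dess–Martin oxidation to the epoxy aldehyde; C4 is quaternary and cannot epimerise.

Step 18
Reactants: 28 C5 epoxy aldehyde
Product: 29 acyclic bis-vinyl compound with C4 vinyl oxirane
Conditions: Ph3PCH3Br, KHMDS, THF, 0 °C; then 28, −78 to 0 °C
Reagents that add atoms: methyltriphenylphosphonium bromide, C[P+](c1ccccc1)(c1ccccc1)c1ccccc1.[Br-]
Why: Wittig methylenation of the non-enolisable aldehyde at low temperature is expected to outrun conjugate addition of the ylide to the acrylate, and gives the vinyl oxirane.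

Step 19
Reactants: 29 acyclic bis-vinyl compound
Product: 30 ten-membered (5Z)-cycloalkene (TMSE ester, C2 OTES)
Conditions: Grubbs II (10 mol%), CH2Cl2 (1 mM), 40 °C
Reagents that add atoms: none
Why: Ring-closing metathesis of the two monosubstituted alkenes; the electron-poor 1,1-disubstituted and trisubstituted alkenes are spectators, and in a ten-membered ring the Z-C5=C6 alkene is the far less strained product.

Step 20
Reactants: 30 ten-membered (5Z)-cycloalkene
Product: 31 seco acid (free C12 acid, free C2–OH)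
Conditions: TBAF, THF, 0 °C to rt; pH 6 phosphate buffer
Reagents that add atoms: none
Why: Fluoride cleaves the TMSE ester by β-elimination and the TES ether by Si–O cleavage; buffered work-up gives the acid, which is used at once because the tertiary vinyl oxirane is acid-labile.

Step 21
Reactants: 31 seco acid
Product: 32 EANPDB:COMP_00180 (target)
Conditions: Pd(PPh3)4 (5 mol%), THF (5 mM), 0 °C to rt
Reagents that add atoms: none
Why: Pd(0) coordinates the C5=C6 bond on the face away from the oxirane oxygen and opens the strained ring with inversion at C4 to an η3-allyl over C4–C5–C6, the acid proton passing to the C15 alkoxide. The carboxylate then bonds to C6 from the side remote from the metal, which is the known palladium-catalysed 1,4-addition of carboxylic acids to vinyl epoxides (Tsuji–Trost type) run intramolecularly. The lactone ring (O, C6, C7, C11, C12) closes 5-exo at the secondary allyl terminus, whereas bonding to the fully substituted C4 would need a seven-membered lactone. C6 is controlled by C4: two inversions bring the lactone oxygen to the allyl face that the oxirane oxygen left, so 4S with C15 in the anti and C3 in the syn allyl position should give 6R together with the ring-trans C4=C5 bond. The selectivity needed is therefore for this allyl isomer; the Z-cyclodecene is expected to secure it because the C3 ring bond cannot lie s-cis to C6 and stands on the face opposite the oxirane oxygen, from where it turns into the syn position on ionisation, and syn/anti exchange at C6 through the η1 form changes neither C6 nor the alkene geometry. The C1–C10 oxirane has no neighbouring alkene, the C8 angelate is homoallylic and the free C2 alcohol is a far weaker nucleophile than the carboxylate, so none of them should interfere.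

**Compound list**

1 | 1,1-diethoxybut-2-yne (but-2-ynal diethyl acetal) | CC#CC(OCC)OCC | starting material
2 | (E)-(4,4-diethoxybut-2-en-2-yl)zirconocene chloride | C/C(=C\C(OCC)OCC)[Zr](Cl)(C1C=CC=C1)C1C=CC=C1 | intermediate
3 | (E)-1,1-diethoxy-3-iodobut-2-ene | C/C(I)=C\C(OCC)OCC | intermediate
4 | methyl (S)-oxirane-2-carboxylate (methyl (S)-glycidate) | COC(=O)[C@@H]1CO1 | starting material
5 | (Z)-(4,4-diethoxybut-2-en-2-yl)lithium | C/C([Li])=C\C(OCC)OCC | intermediate
6 | (E)-(4,4-diethoxybut-2-en-2-yl)magnesium bromide | C/C([Mg]Br)=C\C(OCC)OCC | intermediate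
7 | methyl (2S,4E)-6,6-diethoxy-2-hydroxy-4-methylhex-4-enoate | COC(=O)[C@@H](O)C/C(C)=C/C(OCC)OCC | intermediate
8 | methyl (2S,4E)-6,6-diethoxy-4-methyl-2-(triethylsilyloxy)hex-4-enoate | COC(=O)[C@@H](O[Si](CC)(CC)CC)C/C(C)=C/C(OCC)OCC | intermediate
9 | (diethoxyphosphoryl)acetic acid | CCOP(=O)(CC(=O)O)OCC | starting material
10 | 2-(trimethylsilyl)ethyl (diethoxyphosphoryl)acetate | CCOP(=O)(CC(=O)OCC[Si](C)(C)C)OCC | intermediate
11 | (2S,4E)-6,6-diethoxy-4-methyl-2-(triethylsilyloxy)hex-4-enal | O=C[C@@H](O[Si](CC)(CC)CC)C/C(C)=C/C(OCC)OCC | intermediate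
12 | 2-(trimethylsilyl)ethyl (2E,4S,6E)-8,8-diethoxy-6-methyl-4-(triethylsilyloxy)octa-2,6-dienoate | C[Si](C)(C)CCOC(=O)/C=C/[C@@H](O[Si](CC)(CC)CC)C/C(C)=C/C(OCC)OCC | intermediate
13 | O-trimethylsilyl ketene acetal of the (7R,8S)-7-vinyl adduct | C[Si](C)(C)CCOC(O[Si](C)(C)C)=C[C@@H](C=C)[C@@H](O[Si](CC)(CC)CC)C/C(C)=C/C(OCC)OCC | intermediate
14 | 2-(trimethylsilyl)ethyl (3R,4S,6E)-2-[(dimethylamino)methyl]-8,8-diethoxy-3-ethenyl-6-methyl-4-(triethylsilyloxy)oct-6-enoate (both C2 epimers) | C[Si](C)(C)CCOC(=O)C(CN(C)C)[C@@H](C=C)[C@@H](O[Si](CC)(CC)CC)C/C(C)=C/C(OCC)OCC | intermediate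
15 | N-methyl ammonium iodide of 14 | C[Si](C)(C)CCOC(=O)C(C[N+](C)(C)C)[C@@H](C=C)[C@@H](O[Si](CC)(CC)CC)C/C(C)=C/C(OCC)OCC.[I-] | intermediate
16 | 2-(trimethylsilyl)ethyl (3R,4S,6E)-8,8-diethoxy-3-ethenyl-6-methyl-2-methylidene-4-(triethylsilyloxy)oct-6-enoate | C=C(C(=O)OCC[Si](C)(C)C)[C@@H](C=C)[C@@H](O[Si](CC)(CC)CC)C/C(C)=C/C(OCC)OCC | intermediate
17 | 2-(trimethylsilyl)ethyl (3R,4S,6E)-3-ethenyl-4-hydroxy-6-methyl-2-methylidene-8-oxooct-6-enoate | C=C(C(=O)OCC[Si](C)(C)C)[C@@H](C=C)[C@@H](O)C/C(C)=C/C=O | intermediate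
18 | angelic acid, (Z)-2-methylbut-2-enoic acid | C/C=C(/C)C(=O)O | starting material
19 | 2-(trimethylsilyl)ethyl (3R,4S,6E)-3-ethenyl-6-methyl-2-methylidene-4-{[(2Z)-2-methylbut-2-enoyl]oxy}-8-oxooct-6-enoate (angelate enal) | C=C(C(=O)OCC[Si](C)(C)C)[C@@H](C=C)[C@@H](OC(=O)/C(C)=C\C)C/C(C)=C/C=O | intermediate
20 | 3-chloro-2-(chloromethyl)prop-1-ene | C=C(CCl)CCl | starting material
21 | 1-({[2-(chloromethyl)prop-2-en-1-yl]oxy}methyl)-4-methoxybenzene | C=C(CCl)COCc1ccc(OC)cc1 | intermediate
22 | tributyl(2-{[(4-methoxybenzyl)oxy]methyl}prop-2-en-1-yl)stannane | C=C(COCc1ccc(OC)cc1)C[Sn](CCCC)(CCCC)CCCC | intermediate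
23 | 2-(trimethylsilyl)ethyl (3R,4S,6E,8S)-3-ethenyl-8-hydroxy-10-{[(4-methoxybenzyl)oxy]methyl}-6-methyl-2-methylidene-4-{[(2Z)-2-methylbut-2-enoyl]oxy}undeca-6,10-dienoate (2S alcohol, germacrane numbering) | C=C(C(=O)OCC[Si](C)(C)C)[C@@H](C=C)[C@@H](OC(=O)/C(C)=C\C)C/C(C)=C/[C@@H](O)CC(=C)COCc1ccc(OC)cc1 | intermediate
24 | (1R,2S,7R,8S,10R)-1,10-epoxide of 23, C2–OH free | C=C(C(=O)OCC[Si](C)(C)C)[C@@H](C=C)[C@@H](OC(=O)/C(C)=C\C)C[C@@]1(C)O[C@@H]1[C@@H](O)CC(=C)COCc1ccc(OC)cc1 | intermediate
25 | C2 triethylsilyl ether of 24 | C=C(C(=O)OCC[Si](C)(C)C)[C@@H](C=C)[C@@H](OC(=O)/C(C)=C\C)C[C@@]1(C)O[C@@H]1[C@@H](O[Si](CC)(CC)CC)CC(=C)COCc1ccc(OC)cc1 | intermediate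
26 | C5 allylic alcohol: 25 without the PMB group | C=C(C(=O)OCC[Si](C)(C)C)[C@@H](C=C)[C@@H](OC(=O)/C(C)=C\C)C[C@@]1(C)O[C@@H]1[C@@H](O[Si](CC)(CC)CC)CC(=C)CO | intermediate
27 | (4S)-4,15-epoxide of 26 with C5 primary alcohol | C=C(C(=O)OCC[Si](C)(C)C)[C@@H](C=C)[C@@H](OC(=O)/C(C)=C\C)C[C@@]1(C)O[C@@H]1[C@@H](O[Si](CC)(CC)CC)C[C@]2(CO)CO2 | intermediate
28 | C5 aldehyde of 27 | C=C(C(=O)OCC[Si](C)(C)C)[C@@H](C=C)[C@@H](OC(=O)/C(C)=C\C)C[C@@]1(C)O[C@@H]1[C@@H](O[Si](CC)(CC)CC)C[C@]2(C=O)CO2 | intermediate
29 | acyclic bis-vinyl compound: (4S)-vinyl oxirane, C7 vinyl, (1R,2S,7R,8S,10R) | C=C(C(=O)OCC[Si](C)(C)C)[C@@H](C=C)[C@@H](OC(=O)/C(C)=C\C)C[C@@]1(C)O[C@@H]1[C@@H](O[Si](CC)(CC)CC)C[C@]2(C=C)CO2 | intermediate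
30 | ten-membered (5Z)-cycloalkene, (1R,2S,4S,7R,8S,10R), TMSE ester, C2 OTES | C=C(C(=O)OCC[Si](C)(C)C)[C@H]1/C=C\[C@]4(CO4)C[C@H](O[Si](CC)(CC)CC)[C@H]3O[C@]3(C)C[C@@H]1OC(=O)/C(C)=C\C | intermediate
31 | seco acid, (1R,2S,4S,7R,8S,10R): C4 spiro-oxirane, Z-C5=C6, C12 acid, C8 angelate | C=C(C(=O)O)[C@H]1/C=C\[C@]4(CO4)C[C@H](O)[C@H]3O[C@]3(C)C[C@@H]1OC(=O)/C(C)=C\C | intermediate
32 | EANPDB:COMP_00180, (1R,2S,6R,7R,8S,10R) | C=C1C(=O)O[C@@H]2/C=C(\CO)C[C@H](O)[C@H]3O[C@]3(C)C[C@H](OC(=O)/C(C)=C\C)[C@@H]12 | target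

**Totals**

Total step count: 21. Longest linear sequence: 18 steps (1–3, 5–9, 12–21).

**Steps most likely to fail**

1. Step 21. What may go wrong: ionisation through the C4–C5 rotamer that puts C3 in the anti allyl position, which would lead to the 6-epi lactone with a ring-cis C4=C5 bond; loss of a β-hydrogen from the allyl complex; or re-ionisation of the allylic lactone with erosion of C6. The fallback sets out from 31 and returns at 32. Iodolactonisation (I2, NaHCO3, MeCN/H2O, 0 °C) should let the carboxylate open the iodonium ion of the Z-C5=C6 alkene at C6 in a 5-exo anti addition, giving the iodolactone F1, in which iodine on C5 lies next to the intact C4 spiro-oxirane. Activated zinc (NH4Cl, EtOH, rt) then reduces the C–I bond and opens the oxirane; an anti-periplanar loss of I and the C4–O bond should give the ring-trans C4=C5 bond and the C15 alcohol, that is 32.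

2. Step 19. What may go wrong: slow loading of the catalyst on two hindered vinyl groups (one on the quaternary C4), competing oligomerisation, or formation of an E/Z mixture. The fallback is a relay ring closure that sets out from 28 and returns at 30. Wittig reaction of 28 with the ylide from (hex-5-en-1-yl)triphenylphosphonium bromide (KHMDS, THF, −78 °C) gives the relay triene F2. Ruthenium then loads at the unhindered terminal alkene, expels cyclopentene and so places the carbene directly on C5, which closes onto the C6 vinyl group to give 30.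

3. Step 6. What may go wrong: poor facial selectivity at C7 in the conjugate addition, or incomplete trapping of the ketene acetal by the iminium salt. The fallback sets out from 8 and returns at 16. Aldehyde 11 is isolated after the DIBAL reduction and condensed with 10 (Knoevenagel, TiCl4, N-methylmorpholine, THF, 0 °C) to the alkylidene phosphonoacetate F3. In this doubly activated alkene A1,3 strain holds C8–H in the alkene plane, so copper-catalysed addition of vinylmagnesium bromide anti to the C8–O bond is expected to be more selective. The phosphonate anion formed is then treated with paraformaldehyde (Horner–Wadsworth–Emmons) and gives 16 directly, without 14 and step 7.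

**Further compounds**

F1 | step 21 | iodolactone: 6,12-olide with iodine on C5 and intact (4R) spiro-oxirane | C=C1C(=O)O[C@@H]2[C@@H](I)[C@]4(CO4)C[C@H](O)[C@H]3O[C@]3(C)C[C@H](OC(=O)/C(C)=C\C)[C@@H]12
F2 | step 19 | relay triene: 29 with a (Z)-hepta-1,6-dien-1-yl group in place of the vinyl group on C4 | C=C(C(=O)OCC[Si](C)(C)C)[C@@H](C=C)[C@@H](OC(=O)/C(C)=C\C)C[C@@]1(C)O[C@@H]1[C@@H](O[Si](CC)(CC)CC)C[C@]2(/C=C\CCCC=C)CO2
F3 | step 6 | alkylidene phosphonoacetate from 11 and 10 (E/Z mixture at C7=C11) | CCOP(=O)(OCC)C(C(=O)OCC[Si](C)(C)C)=C[C@@H](O[Si](CC)(CC)CC)C/C(C)=C/C(OCC)OCC
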